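**Strategy**

Everything rests on opening the γ-butyrolactone between its carbonyl carbon and ring oxygen. Before benzylation, C4 of that ring (O1, C2, C3, C4, C5) sits between two unsubstituted methylenes, C3 and C5, so C4 corresponds to the prochiral C3 of a cyclobutanone. A catalyst-controlled Baeyer–Villiger oxidation of cyclobutanone 10, which already carries the (R)-aryl(silyloxy)methyl side chain, inserts the ring oxygen, enlarges the ring from four to five atoms and fixes C4 in one operation. Trans-selective enolate benzylation with an enantiopure dihydrobenzofuran bromide (Evans aldol, then quinone-methide ring closure) and one fluoride desilylation complete the target.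

Key step: step 6

Assumption: metal alkoxides, borate esters and ammonium salts that are only protonated or hydrolysed in the aqueous work-up, and fleeting mechanistic species (Criegee adduct, Claisen dienone, benzylic cation), are not counted as separate compounds; species made in the flask and used in a second operation are numbered.

Abbreviations: TBS = tert-butyldimethylsilyl, MOM = methoxymethyl, TES = triethylsilyl.

**Route**

Step 1
Reactants: 1 4-bromo-2-methoxyphenol
Product: 2 (4-bromo-2-methoxyphenoxy)(tert-butyl)dimethylsilane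
Conditions: TBSCl, imidazole, DMF, rt
Reagents that add atoms: TBSCl, CC(C)(C)[Si](C)(C)Cl
Why: Silylation of the phenol (substitution at silicon, imidazole as base and acyl-type transfer catalyst) masks the acidic OH before the Grignard reagent is made.

Step 2
Reactants: 2 (4-bromo-2-methoxyphenoxy)(tert-butyl)dimethylsilane; 3 3-methylidenecyclobutane-1-carbonitrile
Product: 6 [4-(TBS-oxy)-3-methoxyphenyl](3-methylidenecyclobutyl)methanone, via arylmagnesium bromide 4 (not isolated), via bromomagnesium ketiminate 5 (not isolated)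
Conditions: Mg, THF, 45 °C; then 3, CuBr (2 mol %), reflux; then 1 M HCl, 0 °C → rt
Reagents that add atoms: water, O
Why: Grignard addition to a nitrile stops at the N-magnesio ketimine, which cannot take up a second aryl group, and mild aqueous acid should hydrolyse it to the ketone without harming the aryl silyl ether or the exocyclic alkene.

Step 3
Reactants: 6 [4-(TBS-oxy)-3-methoxyphenyl](3-methylidenecyclobutyl)methanone
Product: 7 (R)-[4-(TBS-oxy)-3-methoxyphenyl](3-methylidenecyclobutyl)methanol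
Conditions: (S)-2-methyl-CBS-oxazaborolidine (20 mol %), catecholborane, toluene, −78 → −40 °C
Reagents that add atoms: none
Why: Corey–Bakshi–Shibata reduction, in which the aryl group acts as the large substituent so that the (S)-catalyst should deliver hydride to the face giving the (R)-carbinol (the sense of acetophenone to (R)-1-phenylethanol), while catecholborane at low temperature should leave the 1,1-disubstituted alkene unhydroborated.

Step 4
Reactants: 7 (R)-[4-(TBS-oxy)-3-methoxyphenyl](3-methylidenecyclobutyl)methanol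
Product: 8 tert-butyl{4-[(R)-(TBS-oxy)(3-methylidenecyclobutyl)methyl]-2-methoxyphenoxy}dimethylsilane
Conditions: TBSOTf, 2,6-lutidine, CH2Cl2, −78 → 0 °C
Reagents that add atoms: TBSOTf, CC(C)(C)[Si](C)(C)OS(=O)(=O)C(F)(F)F
Why: Silylation of the hindered benzylic alcohol with the silyl triflate and a hindered pyridine base takes place at oxygen only, so the carbinol C–O bond and its (R) configuration are untouched.

Step 5
Reactants: 8 tert-butyl{4-[(R)-(TBS-oxy)(3-methylidenecyclobutyl)methyl]-2-methoxyphenoxy}dimethylsilane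
Product: 10 3-[(R)-(TBS-oxy)[4-(TBS-oxy)-3-methoxyphenyl]methyl]cyclobutan-1-one, via vicinal diol 9 (not isolated)
Conditions: K2OsO4·2H2O (2 mol %), NaIO4, 2,6-lutidine, dioxane/H2O, rt
Reagents that add atoms: NaIO4 (oxygen passed on through the osmium catalyst), [Na+].[O-]I(=O)(=O)=O
Why: Lemieux–Johnson oxidation (osmium-catalysed dihydroxylation of the exocyclic alkene, then periodate cleavage of the diol) should unmask the cyclobutanone under buffered conditions that both silyl ethers and the electron-rich arene tolerate.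

Step 6
Reactants: 10 3-[(R)-(TBS-oxy)[4-(TBS-oxy)-3-methoxyphenyl]methyl]cyclobutan-1-one
Product: 11 (4R)-4-[(R)-(TBS-oxy)[4-(TBS-oxy)-3-methoxyphenyl]methyl]oxolan-2-one
Conditions: Sc(OTf)3 (5 mol %), chiral N,N'-dioxide ligand (6 mol %; propane-1,3-diyl-bridged bis(pipecolic acid 2,6-diisopropylanilide) N,N'-dioxide, the antipode giving the (4R)-lactone to be fixed in a trial of both), mCPBA, EtOAc, −20 °C
Reagents that add atoms: mCPBA (3-chloroperbenzoic acid), OOC(=O)c1cccc(Cl)c1
Why: Baeyer–Villiger oxidation: the scandium-bound ketone of 10 adds the peracid to give a Criegee adduct, and one ring methylene then shifts from carbon to the peroxide oxygen with retention while 3-chlorobenzoate leaves. The closest known reaction type is the catalytic desymmetrising Baeyer–Villiger oxidation of prochiral 3-substituted cyclobutanones to β-substituted γ-butyrolactones with a chiral Lewis acid and a peracid. The lactone ring is formed by ring enlargement and not by cyclisation: the 1,2-shift inserts oxygen between C1 and one CH2 of the four-membered ring, and relief of ring strain drives it and should let it outpace oxidation of the electron-rich arene. The new stereocentre C4 of 11 is decided only by which of the two CH2 groups migrates, and this is set by the chiral ligand sphere on scandium, which holds the Criegee adduct so that one C–C bond lies antiperiplanar to the O–O bond; the neighbouring (R)-carbinol centre is a secondary element that may reinforce or oppose it. The step needs group selectivity between two diastereotopic but constitutionally identical primary methylenes (there is no regiochemical question), and the substrate supports a clean outcome by being monosubstituted at C3, by having its carbinol oxygen capped with a bulky silyl group that cannot chelate the metal, and by making the two possible lactones diastereomers that can be told apart and separated.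

Step 7
Reactants: 12 methyl 4-hydroxy-3-methoxybenzoate (methyl vanillate); 13 allyl bromide
Product: 14 methyl 3-methoxy-4-(prop-2-en-1-yloxy)benzoate
Conditions: K2CO3, acetone, reflux
Reagents that add atoms: none
Why: Williamson ether synthesis of the phenoxide with a reactive allylic bromide.

Step 8
Reactants: 14 methyl 3-methoxy-4-(prop-2-en-1-yloxy)benzoate
Product: 15 methyl 4-hydroxy-3-methoxy-5-(prop-2-en-1-yl)benzoate
Conditions: N,N-diethylaniline, 200 °C
Reagents that add atoms: none
Why: Aromatic Claisen rearrangement ([3,3]-sigmatropic shift, then tautomerisation) should deliver the allyl group to C5, the only free ortho position, because the other one carries the methoxy group.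

Step 9
Reactants: 15 methyl 4-hydroxy-3-methoxy-5-(prop-2-en-1-yl)benzoate
Product: 16 methyl 3-methoxy-4-(MOM-oxy)-5-(prop-2-en-1-yl)benzoate
Conditions: MOMCl, iPr2NEt, CH2Cl2, 0 °C → rt
Reagents that add atoms: MOMCl (chloromethyl methyl ether), COCCl
Why: O-alkylation of the phenol to a MOM acetal gives a group that withstands permanganate, boron enolate formation and borohydride but is removed by the acid used later for ring closure.

Step 10
Reactants: 16 methyl 3-methoxy-4-(MOM-oxy)-5-(prop-2-en-1-yl)benzoate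
Product: 17 2-[3-methoxy-5-(methoxycarbonyl)-2-(MOM-oxy)phenyl]acetic acid
Conditions: KMnO4 (cat.), NaIO4, K2CO3, tBuOH/H2O, rt
Reagents that add atoms: NaIO4, [Na+].[O-]I(=O)(=O)=O; water, O
Why: Lemieux–von Rudloff oxidation cleaves the terminal alkene and oxidises the resulting arylacetaldehyde to the arylacetic acid at about pH 8, where the methyl ester and the MOM ether should be stable.

Step 11
Reactants: 17 2-[3-methoxy-5-(methoxycarbonyl)-2-(MOM-oxy)phenyl]acetic acid; 18 (S)-4-benzyl-1,3-oxazolidin-2-one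
Product: 20 methyl 3-{2-[(4S)-4-benzyl-2-oxo-1,3-oxazolidin-3-yl]-2-oxoethyl}-5-methoxy-4-(MOM-oxy)benzoate, via mixed pivalic anhydride 19 (not isolated)
Conditions: PivCl, Et3N, THF, −20 °C; then 18, LiCl, rt
Reagents that add atoms: none
Why: N-acylation of the oxazolidinone through a mixed anhydride (lithium chloride and triethylamine procedure), in which the nucleophile attacks the unhindered arylacetyl carbonyl and not the pivaloyl one.

Step 12
Reactants: 21 vanillin
Product: 22 3-methoxy-4-(MOM-oxy)benzaldehyde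
Conditions: MOMCl, iPr2NEt, CH2Cl2, 0 °C → rt
Reagents that add atoms: MOMCl (chloromethyl methyl ether), COCCl
Why: MOM acetal formation at the phenol gives an aldehyde partner whose protecting group is removed in the same acid step as that of the other ring.

Step 13
Reactants: 20 methyl 3-{2-[(4S)-4-benzyl-2-oxo-1,3-oxazolidin-3-yl]-2-oxoethyl}-5-methoxy-4-(MOM-oxy)benzoate; 22 3-methoxy-4-(MOM-oxy)benzaldehyde
Product: 24 methyl 3-[(2S,3S)-1-[(4S)-4-benzyl-2-oxo-1,3-oxazolidin-3-yl]-3-hydroxy-3-[3-methoxy-4-(MOM-oxy)phenyl]-1-oxopropan-2-yl]-5-methoxy-4-(MOM-oxy)benzoate, via dibutylboron Z-enolate 23 (not isolated)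
Conditions: Bu2BOTf, iPr2NEt, CH2Cl2, 0 °C; then 22, −78 → 0 °C; pH 7 buffer, H2O2, MeOH
Reagents that add atoms: none
Why: Evans syn-aldol reaction, in which the Z-boron enolate reacts through a closed chair (Zimmerman–Traxler) transition state on the face away from the benzyl group of the (S)-auxiliary, so that the aryl-bearing carbon should become (S) and the carbinol (S); only the former is carried into the target.

Step 14
Reactants: 24 methyl 3-[(2S,3S)-1-[(4S)-4-benzyl-2-oxo-1,3-oxazolidin-3-yl]-3-hydroxy-3-[3-methoxy-4-(MOM-oxy)phenyl]-1-oxopropan-2-yl]-5-methoxy-4-(MOM-oxy)benzoate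
Product: 25 methyl 3-[(1S,2R)-1,3-dihydroxy-1-[3-methoxy-4-(MOM-oxy)phenyl]propan-2-yl]-5-methoxy-4-(MOM-oxy)benzoate
Conditions: LiBH4, MeOH (1 equiv), THF, 0 °C
Reagents that add atoms: none
Why: Reductive cleavage of the N-acyl oxazolidinone by hydride, which should attack the activated exocyclic imide carbonyl much faster than the aromatic methyl ester at 0 °C and leave the aryl-bearing stereocentre untouched (its descriptor changes to R only through the priority change).

Step 15
Reactants: 25 methyl 3-[(1S,2R)-1,3-dihydroxy-1-[3-methoxy-4-(MOM-oxy)phenyl]propan-2-yl]-5-methoxy-4-(MOM-oxy)benzoate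
Product: 26 methyl (2S,3R)-2-(4-hydroxy-3-methoxyphenyl)-3-(hydroxymethyl)-7-methoxy-2,3-dihydro-1-benzofuran-5-carboxylate
Conditions: 3 M HCl, THF, 50 °C
Reagents that add atoms: none
Why: Acetal hydrolysis frees both phenols, the para-hydroxybenzylic alcohol ionises to a quinone-methide-type cation, and the neighbouring phenol closes the furan ring (5-exo-trig, reversible under acid) so that the aryl group should end up trans to the hydroxymethyl group, C2 becoming (S) under control of the fixed (R) centre at C3.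

Step 16
Reactants: 26 methyl (2S,3R)-2-(4-hydroxy-3-methoxyphenyl)-3-(hydroxymethyl)-7-methoxy-2,3-dihydro-1-benzofuran-5-carboxylate
Product: 27 methyl (2S,3R)-2-[4-(TBS-oxy)-3-methoxyphenyl]-3-[(TBS-oxy)methyl]-7-methoxy-2,3-dihydro-1-benzofuran-5-carboxylate
Conditions: TBSCl (2.5 equiv), imidazole, DMF, rt
Reagents that add atoms: TBSCl, CC(C)(C)[Si](C)(C)Cl
Why: Silylation of the phenol and the primary alcohol in one operation puts the same fluoride-labile group on every hydroxyl that must survive the enolate chemistry.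

Step 17
Reactants: 27 methyl (2S,3R)-2-[4-(TBS-oxy)-3-methoxyphenyl]-3-[(TBS-oxy)methyl]-7-methoxy-2,3-dihydro-1-benzofuran-5-carboxylate
Product: 28 [(2S,3R)-2-[4-(TBS-oxy)-3-methoxyphenyl]-3-[(TBS-oxy)methyl]-7-methoxy-2,3-dihydro-1-benzofuran-5-yl]methanol
Conditions: iBu2AlH, CH2Cl2, −78 → −20 °C
Reagents that add atoms: none
Why: Hydride reduction of the aromatic ester to the benzylic alcohol, with silyl ethers and the dihydrobenzofuran inert to the aluminium hydride at low temperature.

Step 18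
Reactants: 28 [(2S,3R)-2-[4-(TBS-oxy)-3-methoxyphenyl]-3-[(TBS-oxy)methyl]-7-methoxy-2,3-dihydro-1-benzofuran-5-yl]methanol
Product: 29 (2S,3R)-5-(bromomethyl)-2-[4-(TBS-oxy)-3-methoxyphenyl]-3-[(TBS-oxy)methyl]-7-methoxy-2,3-dihydro-1-benzofuran
Conditions: CBr4, PPh3, CH2Cl2, 0 °C; used at once
Reagents that add atoms: CBr4, BrC(Br)(Br)Br
Why: Appel reaction turns the benzylic alcohol into the bromide through an alkoxyphosphonium salt under neutral conditions, which should spare the silyl ethers and the acid-sensitive benzylic ether of the furan ring.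

Step 19
Reactants: 11 (4R)-4-[(R)-(TBS-oxy)[4-(TBS-oxy)-3-methoxyphenyl]methyl]oxolan-2-one; 29 (2S,3R)-5-(bromomethyl)-2-[4-(TBS-oxy)-3-methoxyphenyl]-3-[(TBS-oxy)methyl]-7-methoxy-2,3-dihydro-1-benzofuran
Product: 31 (3R,4R)-3-{[(2S,3R)-2-[4-(TBS-oxy)-3-methoxyphenyl]-3-[(TBS-oxy)methyl]-7-methoxy-2,3-dihydro-1-benzofuran-5-yl]methyl}-4-[(R)-(TBS-oxy)[4-(TBS-oxy)-3-methoxyphenyl]methyl]oxolan-2-one, via lactone lithium enolate 30 (not isolated)
Conditions: LiN(iPr)2 (LDA), THF, −78 °C; then 29, DMPU, −78 → −30 °C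
Reagents that add atoms: none
Why: Enolate alkylation of a β-substituted γ-butyrolactone, in which the benzylic bromide should approach the enolate face opposite the bulky C4 substituent and so give the 3,4-trans lactone with C3 as (R).

Step 20
Reactants: 31 (3R,4R)-3-{[(2S,3R)-2-[4-(TBS-oxy)-3-methoxyphenyl]-3-[(TBS-oxy)methyl]-7-methoxy-2,3-dihydro-1-benzofuran-5-yl]methyl}-4-[(R)-(TBS-oxy)[4-(TBS-oxy)-3-methoxyphenyl]methyl]oxolan-2-one
Product: 32 (3R,4R)-4-[(R)-hydroxy(4-hydroxy-3-methoxyphenyl)methyl]-3-{[(2S,3R)-2-(4-hydroxy-3-methoxyphenyl)-3-(hydroxymethyl)-7-methoxy-2,3-dihydro-1-benzofuran-5-yl]methyl}oxolan-2-one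
Conditions: TBAF, AcOH, THF, 0 °C → rt
Reagents that add atoms: none
Why: Fluoride-induced cleavage of all four silyl ethers (driven by Si–F bond formation), buffered with acetic acid so that no alkoxide or phenoxide should build up that could translactonise the γ-hydroxy lactone or expel the benzylic oxygen as a quinone methide.

**Compound list**

1 | 4-bromo-2-methoxyphenol | COc1cc(Br)ccc1O | starting material
2 | (4-bromo-2-methoxyphenoxy)(tert-butyl)dimethylsilane | COc1cc(Br)ccc1O[Si](C)(C)C(C)(C)C | intermediate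
3 | 3-methylidenecyclobutane-1-carbonitrile | C=C1CC(C#N)C1 | starting material
4 | [4-(TBS-oxy)-3-methoxyphenyl]magnesium bromide | COc1cc([Mg]Br)ccc1O[Si](C)(C)C(C)(C)C | intermediate (not isolated)
5 | N-bromomagnesio ketimine of 6 | C=C1CC(C1)C(=N[Mg]Br)c1ccc(O[Si](C)(C)C(C)(C)C)c(OC)c1 | intermediate (not isolated)
6 | [4-(TBS-oxy)-3-methoxyphenyl](3-methylidenecyclobutyl)methanone | C=C1CC(C1)C(=O)c1ccc(O[Si](C)(C)C(C)(C)C)c(OC)c1 | intermediate
7 | (R)-[4-(TBS-oxy)-3-methoxyphenyl](3-methylidenecyclobutyl)methanol | C=C1CC(C1)[C@@H](O)c1ccc(O[Si](C)(C)C(C)(C)C)c(OC)c1 | intermediate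
8 | tert-butyl{4-[(R)-(TBS-oxy)(3-methylidenecyclobutyl)methyl]-2-methoxyphenoxy}dimethylsilane | C=C1CC(C1)[C@@H](O[Si](C)(C)C(C)(C)C)c1ccc(O[Si](C)(C)C(C)(C)C)c(OC)c1 | intermediate
9 | 1-(hydroxymethyl)-3-[(R)-(TBS-oxy)[4-(TBS-oxy)-3-methoxyphenyl]methyl]cyclobutan-1-ol (mixture of ring cis and trans isomers) | OCC1(O)CC(C1)[C@@H](O[Si](C)(C)C(C)(C)C)c1ccc(O[Si](C)(C)C(C)(C)C)c(OC)c1 | intermediate (not isolated)
10 | 3-[(R)-(TBS-oxy)[4-(TBS-oxy)-3-methoxyphenyl]methyl]cyclobutan-1-one | O=C1CC(C1)[C@@H](O[Si](C)(C)C(C)(C)C)c1ccc(O[Si](C)(C)C(C)(C)C)c(OC)c1 | intermediate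
11 | (4R)-4-[(R)-(TBS-oxy)[4-(TBS-oxy)-3-methoxyphenyl]methyl]oxolan-2-one | O=C1C[C@H](CO1)[C@@H](O[Si](C)(C)C(C)(C)C)c1ccc(O[Si](C)(C)C(C)(C)C)c(OC)c1 | intermediate
12 | methyl 4-hydroxy-3-methoxybenzoate (methyl vanillate) | COC(=O)c1ccc(O)c(OC)c1 | starting material
13 | allyl bromide | C=CCBr | starting material
14 | methyl 3-methoxy-4-(prop-2-en-1-yloxy)benzoate | COC(=O)c1ccc(OCC=C)c(OC)c1 | intermediate
15 | methyl 4-hydroxy-3-methoxy-5-(prop-2-en-1-yl)benzoate | COC(=O)c1cc(CC=C)c(O)c(OC)c1 | intermediate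
16 | methyl 3-methoxy-4-(MOM-oxy)-5-(prop-2-en-1-yl)benzoate | COC(=O)c1cc(CC=C)c(OCOC)c(OC)c1 | intermediate
17 | 2-[3-methoxy-5-(methoxycarbonyl)-2-(MOM-oxy)phenyl]acetic acid | COC(=O)c1cc(CC(=O)O)c(OCOC)c(OC)c1 | intermediate
18 | (S)-4-benzyl-1,3-oxazolidin-2-one | O=C1N[C@@H](Cc2ccccc2)CO1 | starting material
19 | mixed pivalic anhydride of 17 | COC(=O)c1cc(CC(=O)OC(=O)C(C)(C)C)c(OCOC)c(OC)c1 | intermediate (not isolated)
20 | methyl 3-{2-[(4S)-4-benzyl-2-oxo-1,3-oxazolidin-3-yl]-2-oxoethyl}-5-methoxy-4-(MOM-oxy)benzoate | COC(=O)c1cc(CC(=O)N2[C@@H](Cc3ccccc3)COC2=O)c(OCOC)c(OC)c1 | intermediate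
21 | vanillin | COc1cc(C=O)ccc1O | starting material
22 | 3-methoxy-4-(MOM-oxy)benzaldehyde | COCOc1ccc(C=O)cc1OC | intermediate
23 | dibutylboron Z-enolate of 20 | COC(=O)c1cc(/C=C(\OB(CCCC)CCCC)N2[C@@H](Cc3ccccc3)COC2=O)c(OCOC)c(OC)c1 | intermediate (not isolated)
24 | methyl 3-[(2S,3S)-1-[(4S)-4-benzyl-2-oxo-1,3-oxazolidin-3-yl]-3-hydroxy-3-[3-methoxy-4-(MOM-oxy)phenyl]-1-oxopropan-2-yl]-5-methoxy-4-(MOM-oxy)benzoate | COC(=O)c1cc([C@@H]([C@H](O)c2ccc(OCOC)c(OC)c2)C(=O)N2[C@@H](Cc3ccccc3)COC2=O)c(OCOC)c(OC)c1 | intermediate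
25 | methyl 3-[(1S,2R)-1,3-dihydroxy-1-[3-methoxy-4-(MOM-oxy)phenyl]propan-2-yl]-5-methoxy-4-(MOM-oxy)benzoate | COC(=O)c1cc([C@@H]([C@H](O)c2ccc(OCOC)c(OC)c2)CO)c(OCOC)c(OC)c1 | intermediate
26 | methyl (2S,3R)-2-(4-hydroxy-3-methoxyphenyl)-3-(hydroxymethyl)-7-methoxy-2,3-dihydro-1-benzofuran-5-carboxylate | COc1cc([C@H]2Oc3c(OC)cc(C(=O)OC)cc3[C@@H]2CO)ccc1O | intermediate
27 | methyl (2S,3R)-2-[4-(TBS-oxy)-3-methoxyphenyl]-3-[(TBS-oxy)methyl]-7-methoxy-2,3-dihydro-1-benzofuran-5-carboxylate | COc1cc([C@H]2Oc3c(OC)cc(C(=O)OC)cc3[C@@H]2CO[Si](C)(C)C(C)(C)C)ccc1O[Si](C)(C)C(C)(C)C | intermediate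
28 | [(2S,3R)-2-[4-(TBS-oxy)-3-methoxyphenyl]-3-[(TBS-oxy)methyl]-7-methoxy-2,3-dihydro-1-benzofuran-5-yl]methanol | COc1cc([C@H]2Oc3c(OC)cc(CO)cc3[C@@H]2CO[Si](C)(C)C(C)(C)C)ccc1O[Si](C)(C)C(C)(C)C | intermediate
29 | (2S,3R)-5-(bromomethyl)-2-[4-(TBS-oxy)-3-methoxyphenyl]-3-[(TBS-oxy)methyl]-7-methoxy-2,3-dihydro-1-benzofuran | COc1cc([C@H]2Oc3c(OC)cc(CBr)cc3[C@@H]2CO[Si](C)(C)C(C)(C)C)ccc1O[Si](C)(C)C(C)(C)C | intermediate
30 | lithium enolate of 11 | [Li]OC1=C[C@H](CO1)[C@@H](O[Si](C)(C)C(C)(C)C)c1ccc(O[Si](C)(C)C(C)(C)C)c(OC)c1 | intermediate (not isolated)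
31 | (3R,4R)-3-{[(2S,3R)-2-[4-(TBS-oxy)-3-methoxyphenyl]-3-[(TBS-oxy)methyl]-7-methoxy-2,3-dihydro-1-benzofuran-5-yl]methyl}-4-[(R)-(TBS-oxy)[4-(TBS-oxy)-3-methoxyphenyl]methyl]oxolan-2-one | COc1cc([C@H]2Oc3c(OC)cc(C[C@H]4C(=O)OC[C@@H]4[C@@H](O[Si](C)(C)C(C)(C)C)c4ccc(O[Si](C)(C)C(C)(C)C)c(OC)c4)cc3[C@@H]2CO[Si](C)(C)C(C)(C)C)ccc1O[Si](C)(C)C(C)(C)C | intermediate
32 | (3R,4R)-4-[(R)-hydroxy(4-hydroxy-3-methoxyphenyl)methyl]-3-{[(2S,3R)-2-(4-hydroxy-3-methoxyphenyl)-3-(hydroxymethyl)-7-methoxy-2,3-dihydro-1-benzofuran-5-yl]methyl}oxolan-2-one (CNP0233460.1) | COc1cc([C@H]2Oc3c(OC)cc(C[C@H]4C(=O)OC[C@@H]4[C@@H](O)c4ccc(O)c(OC)c4)cc3[C@@H]2CO)ccc1O | target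

**Step count and risks**

Total step count: 20. Longest linear sequence: 13 steps (steps 7–11 and 13–20, from methyl vanillate 12).

Steps most likely to fail:

1. Step 6. The two ring methylenes may be discriminated poorly, either because the catalyst and the carbinol centre are mismatched or because uncatalysed oxidation by the peracid competes; the Lewis acid may also ionise the benzylic silyl ether. The fallback sets out from 10 and gives up catalyst control: an uncatalysed, buffered Baeyer–Villiger oxidation (mCPBA, NaHCO3, CH2Cl2, 0 °C) should give 11 together with its C4 epimer, the (4S)-lactone F1. Because the carbinol centre makes the two lactones diastereomers, they should be separable on silica or by preparative HPLC, and the route is rejoined at 11.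

2. Step 19. The electron-rich benzylic bromide may decompose under the basic conditions, C-alkylation of the hindered enolate may be slow, and proton exchange may lead to double alkylation. The fallback sets out from 28 and 11 and replaces alkylation by aldol condensation and reduction. Alcohol 28 is oxidised with MnO2 in CH2Cl2 to the benzofuran-5-carbaldehyde F2. Enolate 30 (from 11 and LDA, −78 °C) is added to F2 to give the β-hydroxy lactone F3 as a mixture of carbinol epimers. MsCl and Et3N convert F3 into the mesylate F4, and DBU eliminates it to the (E)-benzylidene lactone F5. Conjugate reduction with [(Ph3P)CuH]6 in toluene should then give the benzyl lactone, possibly with some of the 3,4-cis lactone F6, which DBU should equilibrate at C3 to the trans isomer. The route is rejoined at 31.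

3. Step 14. The α-aryl-β-hydroxy imide may undergo retro-aldol cleavage under the basic hydride conditions, and the aromatic ester may be reduced in competition. The fallback sets out from 24 and caps the carbinol first: TESOTf and 2,6-lutidine give the TES ether F7, which can no longer fragment; LiBH4 then removes the auxiliary to give the primary alcohol F8; and 3 M HCl in THF removes the TES and MOM groups and closes the furan ring as in step 15. The route is rejoined at 26.

**Further compounds**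

F1 | step 6 | (4S)-4-[(R)-(TBS-oxy)[4-(TBS-oxy)-3-methoxyphenyl]methyl]oxolan-2-one (C4 epimer of 11) | O=C1C[C@@H](CO1)[C@@H](O[Si](C)(C)C(C)(C)C)c1ccc(O[Si](C)(C)C(C)(C)C)c(OC)c1
F2 | step 19 | (2S,3R)-2-[4-(TBS-oxy)-3-methoxyphenyl]-3-[(TBS-oxy)methyl]-7-methoxy-2,3-dihydro-1-benzofuran-5-carbaldehyde | COc1cc([C@H]2Oc3c(OC)cc(C=O)cc3[C@@H]2CO[Si](C)(C)C(C)(C)C)ccc1O[Si](C)(C)C(C)(C)C
F3 | step 19 | β-hydroxy lactone from 30 and F2 (31 with OH on the benzylic CH, carbinol epimers) | COc1cc([C@H]2Oc3c(OC)cc(C(O)[C@H]4C(=O)OC[C@@H]4[C@@H](O[Si](C)(C)C(C)(C)C)c4ccc(O[Si](C)(C)C(C)(C)C)c(OC)c4)cc3[C@@H]2CO[Si](C)(C)C(C)(C)C)ccc1O[Si](C)(C)C(C)(C)C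
F4 | step 19 | methanesulfonate of F3 | COc1cc([C@H]2Oc3c(OC)cc(C(OS(C)(=O)=O)[C@H]4C(=O)OC[C@@H]4[C@@H](O[Si](C)(C)C(C)(C)C)c4ccc(O[Si](C)(C)C(C)(C)C)c(OC)c4)cc3[C@@H]2CO[Si](C)(C)C(C)(C)C)ccc1O[Si](C)(C)C(C)(C)C
F5 | step 19 | (E)-3-benzylidene lactone (4R, side-chain R) | COc1cc([C@H]2Oc3c(OC)cc(/C=C4/C(=O)OC[C@@H]4[C@@H](O[Si](C)(C)C(C)(C)C)c4ccc(O[Si](C)(C)C(C)(C)C)c(OC)c4)cc3[C@@H]2CO[Si](C)(C)C(C)(C)C)ccc1O[Si](C)(C)C(C)(C)C
F6 | step 19 | 3,4-cis lactone (C3 epimer of 31) | COc1cc([C@H]2Oc3c(OC)cc(C[C@@H]4C(=O)OC[C@@H]4[C@@H](O[Si](C)(C)C(C)(C)C)c4ccc(O[Si](C)(C)C(C)(C)C)c(OC)c4)cc3[C@@H]2CO[Si](C)(C)C(C)(C)C)ccc1O[Si](C)(C)C(C)(C)C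
F7 | step 14 | TES ether of 24 | COC(=O)c1cc([C@@H]([C@H](O[Si](CC)(CC)CC)c2ccc(OCOC)c(OC)c2)C(=O)N2[C@@H](Cc3ccccc3)COC2=O)c(OCOC)c(OC)c1
F8 | step 14 | methyl 3-[(1S,2R)-3-hydroxy-1-[3-methoxy-4-(MOM-oxy)phenyl]-1-(TES-oxy)propan-2-yl]-5-methoxy-4-(MOM-oxy)benzoate | COC(=O)c1cc([C@@H]([C@H](O[Si](CC)(CC)CC)c2ccc(OCOC)c(OC)c2)CO)c(OCOC)c(OC)c1
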